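The isoflavone is disconnected at C3–C4 of ring C. With O1–C2 in place as an aryl ether, both carbons are carbonyl carbons: C4 is the aldehyde on ring A and C3 the aryl ketone that carries ring B. A triazolylidene carbene inverts the polarity of C4 and adds it to C3, so one catalytic operation forms C3–C4 and closes ring C as a racemic 3-hydroxychroman-4-one. The precursor is the phenacyl ether of a 2-hydroxy-3-methoxybenzaldehyde: the C8 methoxy group is already in place and O5, O7 and O3′ are benzyl ethers. Dehydration across C2–C3 and one hydrogenolysis then give isoirigenin.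

Key step: step 12

Remark: the ketol is made as the racemate because its only stereocenter, C3, becomes trigonal in the following dehydration; benzyl ethers are kept on O5, O7 and O3′ so that one neutral hydrogenolysis ends the route, and the methyl group on O8 is placed by a Baeyer–Villiger sequence in which a transient methoxymethyl group marks the oxygen that becomes O1, so that no ambiguity between C6 and C8 can arise.

Step 1
Reactants: 1 2,4,6-trihydroxybenzaldehyde
Product: 2 2,4-bis(benzyloxy)-6-hydroxybenzaldehyde
Conditions: BnBr (2.05 equiv), K2CO3 (2.1 equiv), DMF, 0 °C → rt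
Reagents that add atoms: benzyl bromide, BrCc1ccccc1
Why: Williamson ether synthesis in which the para hydroxyl and one ortho hydroxyl are alkylated, while the last ortho hydroxyl is hydrogen-bonded to the aldehyde and least nucleophilic, so that two equivalents of halide should stop at the dibenzyl ether.

Step 2
Reactants: 2 2,4-bis(benzyloxy)-6-hydroxybenzaldehyde
Product: 3 2,4-bis(benzyloxy)-6-(methoxymethoxy)benzaldehyde
Conditions: NaH, MOMCl, DMF, 0 °C → rt
Reagents that add atoms: chloromethyl methyl ether, COCCl
Why: O-alkylation of the sodium phenoxide with an α-chloro ether (acetal protection); the methoxymethyl group marks the future O1 and, unlike a silyl or acyl group, cannot migrate to the neighbouring oxygen created in step 3.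

Step 3
Reactants: 3 2,4-bis(benzyloxy)-6-(methoxymethoxy)benzaldehyde
Product: 5 2,4-bis(benzyloxy)-6-(methoxymethoxy)phenol, via aryl formate 4 (not isolated)
Conditions: mCPBA, CH2Cl2, 0 °C → rt; NaHCO3 wash; then K2CO3 (cat.), MeOH, rt
Reagents that add atoms: meta-chloroperoxybenzoic acid, O=C(OO)c1cccc(Cl)c1
Why: Baeyer–Villiger oxidation (Dakin type) in which the electron-rich trialkoxyphenyl group migrates in preference to hydrogen to give the formate, which also shields the new oxygen from over-oxidation until methanolysis releases the phenol; acetal and benzyl ethers are inert to both stages.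

Step 4
Reactants: 5 2,4-bis(benzyloxy)-6-(methoxymethoxy)phenol
Product: 6 1,5-bis(benzyloxy)-2-methoxy-3-(methoxymethoxy)benzene
Conditions: MeI, K2CO3, DMF, rt
Reagents that add atoms: iodomethane, CI
Why: Williamson methylation of the only free phenol places the methyl group on the oxygen that becomes the C8 methoxy group, flanked by the future O1 and O7.

Step 5
Reactants: 6 1,5-bis(benzyloxy)-2-methoxy-3-(methoxymethoxy)benzene
Product: 7 3,5-bis(benzyloxy)-2-methoxyphenol
Conditions: HCl (cat.), MeOH, 50 °C
Reagents that add atoms: none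
Why: Acid-catalysed acetal exchange with methanol cleaves the methoxymethyl ether as dimethoxymethane, whereas benzyl and methyl aryl ethers do not react with dilute acid.

Step 6
Reactants: 7 3,5-bis(benzyloxy)-2-methoxyphenol
Product: 9 4,6-bis(benzyloxy)-2-hydroxy-3-methoxybenzaldehyde, via hydroxymethylphenol 8 (not isolated)
Conditions: MgCl2, Et3N, (CH2O)n, MeCN, reflux
Reagents that add atoms: paraformaldehyde (as formaldehyde), C=O
Why: Magnesium-mediated ortho-formylation of a phenol, in which the magnesium phenoxide delivers formaldehyde to the only free ortho carbon and a second formaldehyde oxidises the hydroxymethyl intermediate by Oppenauer-type hydride transfer; the para carbon between the two benzyloxy groups is not reached by this chelate-controlled pathway.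

Step 7
Reactants: 10 3-hydroxy-4,5-dimethoxybenzaldehyde
Product: 11 3-(benzyloxy)-4,5-dimethoxybenzaldehyde
Conditions: BnBr, K2CO3, DMF, rt
Reagents that add atoms: benzyl bromide, BrCc1ccccc1
Why: Williamson ether synthesis on the single phenol, which must be masked before the bromination and the phenoxide alkylation that follow.

Step 8
Reactants: 11 3-(benzyloxy)-4,5-dimethoxybenzaldehyde
Product: 12 1-[3-(benzyloxy)-4,5-dimethoxyphenyl]ethanol (racemic)
Conditions: MeMgBr, THF, 0 °C; H2O
Reagents that add atoms: methylmagnesium bromide, C[Mg]Br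
Why: Grignard addition to the aldehyde; the carbinol stereocenter is formed as a racemate and disappears in step 9.

Step 9
Reactants: 12 1-[3-(benzyloxy)-4,5-dimethoxyphenyl]ethanol (racemic)
Product: 13 1-[3-(benzyloxy)-4,5-dimethoxyphenyl]ethanone
Conditions: MnO2, CH2Cl2, rt
Reagents that add atoms: none
Why: MnO2 oxidation of a secondary benzylic alcohol to the aryl methyl ketone, with ethers untouched.

Step 10
Reactants: 13 1-[3-(benzyloxy)-4,5-dimethoxyphenyl]ethanone
Product: 14 2-bromo-1-[3-(benzyloxy)-4,5-dimethoxyphenyl]ethanone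
Conditions: CuBr2 (2 equiv), EtOAc–CHCl3, reflux
Reagents that add atoms: copper dibromide (CuBr2), Br[Cu]Br
Why: α-Bromination of an aryl methyl ketone through its enol with CuBr2, a reagent that stops at the monobromide and spares the acyl-deactivated aromatic ring.

Step 11
Reactants: 9 4,6-bis(benzyloxy)-2-hydroxy-3-methoxybenzaldehyde; 14 2-bromo-1-[3-(benzyloxy)-4,5-dimethoxyphenyl]ethanone
Product: 15 4,6-bis(benzyloxy)-2-{2-[3-(benzyloxy)-4,5-dimethoxyphenyl]-2-oxoethoxy}-3-methoxybenzaldehyde
Conditions: K2CO3 (1.1 equiv), DMF, 0 °C → rt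
Reagents that add atoms: none
Why: Williamson O-alkylation (SN2 at the carbonyl-activated primary bromide) forms the O1–C2 ether; a mild base in small excess and low temperature are chosen because the keto-aldehyde can undergo base-induced aldol cyclisation (Rap–Stoermer condensation) on heating.

Step 12
Reactants: 15 4,6-bis(benzyloxy)-2-{2-[3-(benzyloxy)-4,5-dimethoxyphenyl]-2-oxoethoxy}-3-methoxybenzaldehyde
Product: 16 5,7-bis(benzyloxy)-3-[3-(benzyloxy)-4,5-dimethoxyphenyl]-3-hydroxy-8-methoxychroman-4-one (racemic)
Conditions: 2-(pentafluorophenyl)-6,7-dihydro-5H-pyrrolo[2,1-c][1,2,4]triazol-2-ium tetrafluoroborate (20 mol%), i-Pr2NEt (20 mol%), toluene (0.05 M), 60 °C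
Reagents that add atoms: none
Why: The carbene released from the triazolium salt adds to the aldehyde carbon C4, proton transfer gives the Breslow enaminol as an acyl anion equivalent, this attacks the tethered ketone carbon C3, and collapse of the adduct releases the carbene and leaves the tertiary ketol. The closest known reaction type is the carbene-catalysed intramolecular crossed aldehyde–ketone benzoin reaction of 2-(2-oxoalkoxy)benzaldehydes to 3-hydroxychroman-4-ones. Ring C closes in a 6-exo-trig mode, the attacked C=O lying outside the new ring C4–C4a–C8a–O1–C2–C3. The new stereocenter C3 is formed without control by the achiral catalyst, which is acceptable because step 13 makes C3 trigonal. The step needs the aldehyde as donor and the ketone as acceptor, and ring closure in preference to intermolecular benzoin coupling or aldol reaction of the acidic O–CH2–C=O unit; this is secured because only the aldehyde can form a Breslow intermediate, by the six-membered tether at high dilution, and by a weak amine base in substoichiometric amount. The two ortho alkoxy groups and the electron-rich ring A slow the carbene addition, hence the electron-poor N-pentafluorophenyl triazolium salt, whose aldehyde adducts deprotonate readily, and gentle heating.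

Step 13
Reactants: 16 5,7-bis(benzyloxy)-3-[3-(benzyloxy)-4,5-dimethoxyphenyl]-3-hydroxy-8-methoxychroman-4-one (racemic)
Product: 18 5,7-bis(benzyloxy)-3-[3-(benzyloxy)-4,5-dimethoxyphenyl]-8-methoxy-4H-chromen-4-one, via chlorosulfite ester 17 (not isolated)
Conditions: SOCl2, pyridine, CH2Cl2, 0 °C → rt
Reagents that add atoms: none
Why: Dehydration of a tertiary α-ketol through its chlorosulfite with pyridine-induced E2 elimination, the classical SOCl2–pyridine dehydration of tertiary alcohols; only C2 carries β-hydrogens, so only the C2=C3 enol ether can form, which completes the conjugated chromen-4-one and erases the C3 stereocenter.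

Step 14
Reactants: 18 5,7-bis(benzyloxy)-3-[3-(benzyloxy)-4,5-dimethoxyphenyl]-8-methoxy-4H-chromen-4-one
Product: 19 isoirigenin [5,7-dihydroxy-3-(3-hydroxy-4,5-dimethoxyphenyl)-8-methoxy-4H-chromen-4-one]
Conditions: H2 (1 atm), 10% Pd/C, EtOAc–MeOH, rt
Reagents that add atoms: none
Why: Catalytic hydrogenolysis of three benzyl aryl ethers, which should be faster than hydrogenation of the vinylogous-ester C2=C3 bond when the reaction is stopped after uptake of three equivalents of hydrogen; the methyl ethers are untouched.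

Compound list
1 | 2,4,6-trihydroxybenzaldehyde | O=Cc1c(O)cc(O)cc1O | starting material
2 | 2,4-bis(benzyloxy)-6-hydroxybenzaldehyde | O=Cc1c(O)cc(OCc2ccccc2)cc1OCc1ccccc1 | intermediate
3 | 2,4-bis(benzyloxy)-6-(methoxymethoxy)benzaldehyde | COCOc1cc(OCc2ccccc2)cc(OCc2ccccc2)c1C=O | intermediate
4 | 2,4-bis(benzyloxy)-6-(methoxymethoxy)phenyl formate (not isolated) | COCOc1cc(OCc2ccccc2)cc(OCc2ccccc2)c1OC=O | intermediate
5 | 2,4-bis(benzyloxy)-6-(methoxymethoxy)phenol | COCOc1cc(OCc2ccccc2)cc(OCc2ccccc2)c1O | intermediate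
6 | 1,5-bis(benzyloxy)-2-methoxy-3-(methoxymethoxy)benzene | COCOc1cc(OCc2ccccc2)cc(OCc2ccccc2)c1OC | intermediate
7 | 3,5-bis(benzyloxy)-2-methoxyphenol | COc1c(O)cc(OCc2ccccc2)cc1OCc1ccccc1 | intermediate
8 | 3,5-bis(benzyloxy)-2-(hydroxymethyl)-6-methoxyphenol (not isolated) | COc1c(O)c(CO)c(OCc2ccccc2)cc1OCc1ccccc1 | intermediate
9 | 4,6-bis(benzyloxy)-2-hydroxy-3-methoxybenzaldehyde | COc1c(O)c(C=O)c(OCc2ccccc2)cc1OCc1ccccc1 | intermediate
10 | 3-hydroxy-4,5-dimethoxybenzaldehyde | COc1cc(C=O)cc(O)c1OC | starting material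
11 | 3-(benzyloxy)-4,5-dimethoxybenzaldehyde | COc1cc(C=O)cc(OCc2ccccc2)c1OC | intermediate
12 | 1-[3-(benzyloxy)-4,5-dimethoxyphenyl]ethanol (racemic) | COc1cc(C(C)O)cc(OCc2ccccc2)c1OC | intermediate
13 | 1-[3-(benzyloxy)-4,5-dimethoxyphenyl]ethanone | COc1cc(C(C)=O)cc(OCc2ccccc2)c1OC | intermediate
14 | 2-bromo-1-[3-(benzyloxy)-4,5-dimethoxyphenyl]ethanone | COc1cc(C(=O)CBr)cc(OCc2ccccc2)c1OC | intermediate
15 | 4,6-bis(benzyloxy)-2-{2-[3-(benzyloxy)-4,5-dimethoxyphenyl]-2-oxoethoxy}-3-methoxybenzaldehyde | COc1c(OCC(=O)c2cc(OC)c(OC)c(OCc3ccccc3)c2)c(C=O)c(OCc2ccccc2)cc1OCc1ccccc1 | intermediate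
16 | 5,7-bis(benzyloxy)-3-[3-(benzyloxy)-4,5-dimethoxyphenyl]-3-hydroxy-8-methoxychroman-4-one (racemic) | COc1cc(C2(O)COc3c(OC)c(OCc4ccccc4)cc(OCc4ccccc4)c3C2=O)cc(OCc2ccccc2)c1OC | intermediate
17 | 5,7-bis(benzyloxy)-3-[3-(benzyloxy)-4,5-dimethoxyphenyl]-8-methoxy-4-oxochroman-3-yl chlorosulfite (racemic, not isolated) | COc1cc(C2(OS(=O)Cl)COc3c(OC)c(OCc4ccccc4)cc(OCc4ccccc4)c3C2=O)cc(OCc2ccccc2)c1OC | intermediate
18 | 5,7-bis(benzyloxy)-3-[3-(benzyloxy)-4,5-dimethoxyphenyl]-8-methoxy-4H-chromen-4-one | COc1cc(-c2coc3c(OC)c(OCc4ccccc4)cc(OCc4ccccc4)c3c2=O)cc(OCc2ccccc2)c1OC | intermediate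
19 | isoirigenin | COc1cc(-c2coc3c(OC)c(O)cc(O)c3c2=O)cc(O)c1OC | target

Total step count: 14. Longest linear sequence: 10 (steps 1–6 and 11–14).

Steps most likely to fail

Step 12. Carbene addition to the di-ortho-alkoxy, electron-rich aldehyde may be slow or reversible, so that enolisation of the O–CH2–C=O unit and aldol condensation outrun the benzoin closure. The fallback builds ring C by the oxidative 1,2-aryl shift of a chalcone and sets out from salicylaldehyde 9, with ring B aldehyde 11 as partner. Excess MeMgBr (THF, 0 °C) should convert 9 into 1-[4,6-bis(benzyloxy)-2-hydroxy-3-methoxyphenyl]ethanol F1, and MnO2 (CH2Cl2, rt) should oxidise this to 1-[4,6-bis(benzyloxy)-2-hydroxy-3-methoxyphenyl]ethanone F2. Claisen–Schmidt condensation of F2 with 11 (KOH, EtOH, rt) should give (E)-1-[4,6-bis(benzyloxy)-2-hydroxy-3-methoxyphenyl]-3-[3-(benzyloxy)-4,5-dimethoxyphenyl]prop-2-en-1-one F3. Tl(NO3)3 in MeOH–HC(OMe)3 should then move ring B from the β to the α carbon and give 1-[4,6-bis(benzyloxy)-2-hydroxy-3-methoxyphenyl]-2-[3-(benzyloxy)-4,5-dimethoxyphenyl]-3,3-dimethoxypropan-1-one F4. Warm HCl in MeOH closes ring C with loss of methanol, and the route is rejoined at isoflavone 18, so that steps 11 to 13 are bypassed.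

Step 11. The hindered, chelated phenoxide may alkylate slowly, and the keto-aldehyde may be lost by base-induced intramolecular aldol condensation while it forms. The fallback carries the ketone at the alcohol oxidation level, which has no acidic methylene group, and sets out from aldehyde 11. Corey–Chaykovsky methylenation (Me3S+ I−, NaH, DMSO–THF) should give 2-[3-(benzyloxy)-4,5-dimethoxyphenyl]oxirane F5. Opening of F5 at its terminal carbon by the phenoxide of 9 (K2CO3, DMF, 70 °C) should give 4,6-bis(benzyloxy)-2-{2-[3-(benzyloxy)-4,5-dimethoxyphenyl]-2-hydroxyethoxy}-3-methoxybenzaldehyde F6. Oxidation with Dess–Martin periodinane (CH2Cl2, rt), without base, returns to the route at keto-aldehyde 15.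

Step 13. The chlorosulfite may ionise, and α-ketol (acyloin) rearrangement or substitution by chloride may take the place of elimination. The fallback removes the C3 oxygen reductively and restores the unsaturation by dehydrogenation, setting out from ketol 16. SmI2 (THF–MeOH, −78 °C) should cleave the C3–O bond α to the ketone and give 5,7-bis(benzyloxy)-3-[3-(benzyloxy)-4,5-dimethoxyphenyl]-8-methoxychroman-4-one F7. DDQ (dioxane, reflux) should dehydrogenate F7 across C2–C3, and the route is rejoined at isoflavone 18.

Further compounds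
F1 | step 12 | 1-[4,6-bis(benzyloxy)-2-hydroxy-3-methoxyphenyl]ethanol (racemic) | COc1c(O)c(C(C)O)c(OCc2ccccc2)cc1OCc1ccccc1
F2 | step 12 | 1-[4,6-bis(benzyloxy)-2-hydroxy-3-methoxyphenyl]ethanone | COc1c(O)c(C(C)=O)c(OCc2ccccc2)cc1OCc1ccccc1
F3 | step 12 | (E)-1-[4,6-bis(benzyloxy)-2-hydroxy-3-methoxyphenyl]-3-[3-(benzyloxy)-4,5-dimethoxyphenyl]prop-2-en-1-one | COc1cc(/C=C/C(=O)c2c(O)c(OC)c(OCc3ccccc3)cc2OCc2ccccc2)cc(OCc2ccccc2)c1OC
F4 | step 12 | 1-[4,6-bis(benzyloxy)-2-hydroxy-3-methoxyphenyl]-2-[3-(benzyloxy)-4,5-dimethoxyphenyl]-3,3-dimethoxypropan-1-one (racemic) | COc1cc(C(C(OC)OC)C(=O)c2c(O)c(OC)c(OCc3ccccc3)cc2OCc2ccccc2)cc(OCc2ccccc2)c1OC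
F5 | step 11 | 2-[3-(benzyloxy)-4,5-dimethoxyphenyl]oxirane (racemic) | COc1cc(C2CO2)cc(OCc2ccccc2)c1OC
F6 | step 11 | 4,6-bis(benzyloxy)-2-{2-[3-(benzyloxy)-4,5-dimethoxyphenyl]-2-hydroxyethoxy}-3-methoxybenzaldehyde (racemic) | COc1c(OCC(O)c2cc(OC)c(OC)c(OCc3ccccc3)c2)c(C=O)c(OCc2ccccc2)cc1OCc1ccccc1
F7 | step 13 | 5,7-bis(benzyloxy)-3-[3-(benzyloxy)-4,5-dimethoxyphenyl]-8-methoxychroman-4-one (racemic) | COc1cc(C2COc3c(OC)c(OCc4ccccc4)cc(OCc4ccccc4)c3C2=O)cc(OCc2ccccc2)c1OC
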